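**Strategy.** Everything rests on closing ring B last, at C8–C9 (labdane numbering). C9 is α to the C11 carbonyl carbon and C8 carries only the exocyclic carbon C17, so a C9=C11 enol ether can add to a C8≡C17 alkyne hung through C7 from the C6 carbinol of an intact ring A. One gold-catalysed 6-exo-dig closure then forms C8–C9, ring B, the 8(17)-methylene, the C11 aldehyde and the C9 stereocentre. Its precursor is a cyclohexane with C10, C5 and C6 already set: C10 bears methyl C20 and the silyl enol ether, C5 the silyl-protected homopropargylic carbinol. C10 comes from an asymmetric allylation, C5 from a tethered hydroboration, C6 from a reagent-controlled propargylation.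

Key step: step 11

Remark: C1–C5 and C10 make up ring A and C5–C10 ring B, the methyls are C18 and C19 (on C4), C20 (on C10) and C17 (on C8), and the chain on C9 runs C11 to C16; enol ethers 13–16 are drawn E, and any Z isomer should give the same aldehyde 17 because C9 becomes stereogenic only on ring closure and stays epimerisable there.

**Route**

Step 1
Reactants: 1 2,2,6-trimethylcyclohexan-1-one; 2 allyl chloroformate
Product: 3 allyl 2,6,6-trimethylcyclohex-1-en-1-yl carbonate
Conditions: LiN(SiMe3)2, THF, 0 °C; then 2, −78 → 0 °C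
Reagents that add atoms: none
Why: The ketone has a single enolisable α-CH (the future C10), and the hard chloroformate acylates the hindered tetrasubstituted lithium enolate on oxygen (enolate O-acylation) to give the enol carbonate.

Step 2
Reactants: 3 allyl 2,6,6-trimethylcyclohex-1-en-1-yl carbonate
Product: 4 (S)-2-allyl-2,6,6-trimethylcyclohexan-1-one
Conditions: Pd2(dba)3 (2.5 mol %), (S)-t-Bu-PHOX (6 mol %), THF, 25 °C
Reagents that add atoms: none
Why: In this decarboxylative asymmetric allylic alkylation (Tsuji–Trost type) zerovalent palladium ionises the carbonate, CO2 is lost and the enolate recombines with the π-allyl fragment inside the chiral phosphinooxazoline pocket, the (S)-ligand being the one known to give the (S)-α-quaternary ketone in this series, which sets C10.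

Step 3
Reactants: 4 (S)-2-allyl-2,6,6-trimethylcyclohexan-1-one
Product: 5 (S)-2,6,6-trimethyl-2-[(E)-prop-1-en-1-yl]cyclohexan-1-one
Conditions: PdCl2(MeCN)2 (10 mol %), toluene, 60 °C
Reagents that add atoms: none
Why: Alkene isomerisation by palladium hydride addition–elimination moves the terminal double bond one position to the more stable E-propenyl group and must stop there because C10 is quaternary, while the non-enolisable ketone and C10 are untouched.

Step 4
Reactants: 5 (S)-2,6,6-trimethyl-2-[(E)-prop-1-en-1-yl]cyclohexan-1-one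
Product: 7 (S)-1,3,3-trimethyl-2-oxocyclohexane-1-carbaldehyde, via secondary ozonide 6 (not isolated)
Conditions: O3, CH2Cl2, −78 °C; then PPh3, −78 → 25 °C
Reagents that add atoms: ozone, [O-][O+]=O
Why: Ozonolysis (Criegee mechanism) with reductive work-up cleaves the only alkene and leaves C9 as an aldehyde on the quaternary C10, which has no α-hydrogen and cannot epimerise.

Step 5
Reactants: 7 (S)-1,3,3-trimethyl-2-oxocyclohexane-1-carbaldehyde
Product: 9 (S)-1-ethenyl-1,3,3-trimethyl-2-methylidenecyclohexane, via (S)-2-ethenyl-2,6,6-trimethylcyclohexan-1-one 8 (not isolated)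
Conditions: Ph3PCH3Br (3 equiv), KOt-Bu (2.9 equiv), toluene, 0 °C, then 110 °C
Reagents that add atoms: methyltriphenylphosphonium bromide, C[P+](c1ccccc1)(c1ccccc1)c1ccccc1.[Br-]
Why: In this double Wittig methylenation the aldehyde reacts cold to give vinyl ketone 8 (C9=C11), and the hindered ketone, which can neither enolise nor epimerise, is then forced to the exocyclic methylene (C5=C6) with excess ylide in hot toluene, the forcing conditions used for hindered ketones.

Step 6
Reactants: 9 (S)-1-ethenyl-1,3,3-trimethyl-2-methylidenecyclohexane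
Product: 11 2-[(1S,2R)-2-(hydroxymethyl)-1,3,3-trimethylcyclohexyl]ethan-1-ol, via trans-fused B-thexylborinane 10 (not isolated)
Conditions: ThxBH2 (from BH3·THF, 2,3-dimethylbut-2-ene), THF, 0 → 25 °C, slow addition of 9; then NaOH, H2O2, 0 → 50 °C
Reagents that add atoms: hydrogen peroxide, OO
Why: In this cyclic hydroboration of a 1,4-diene thexylborane adds first to the unhindered vinyl group at C11, and the remaining B–H is delivered intramolecularly to C5=C6 through a six-membered borinane transition state that is only reachable with C9 equatorial and from the face opposite the syn-axial methyls C19 and C20, so H5 ends up anti to C20 (C5 set as R), and oxidation with retention gives the 6,11-diol.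

Step 7
Reactants: 11 2-[(1S,2R)-2-(hydroxymethyl)-1,3,3-trimethylcyclohexyl]ethan-1-ol
Product: 12 (1R,2S)-2,6,6-trimethyl-2-(2-oxoethyl)cyclohexane-1-carbaldehyde
Conditions: (COCl)2, DMSO, CH2Cl2, −78 °C; then i-Pr2NEt, −78 → −20 °C
Reagents that add atoms: none
Why: In the Swern oxidation both primary hydroxyls are turned into alkoxysulfonium ions before base is added, which prevents lactol and lactone formation, and H5, buried between two quaternary carbons, should not epimerise under these cold and brief conditions.

Step 8
Reactants: 12 (1R,2S)-2,6,6-trimethyl-2-(2-oxoethyl)cyclohexane-1-carbaldehyde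
Product: 13 (1R,2S)-2,6,6-trimethyl-2-[(E)-2-(triisopropylsilyloxy)ethenyl]cyclohexane-1-carbaldehyde
Conditions: TIPSOTf (1.05 equiv), Et3N, CH2Cl2, −78 → −20 °C
Reagents that add atoms: triisopropylsilyl trifluoromethanesulfonate, CC(C)[Si](C(C)C)(C(C)C)OS(=O)(=O)C(F)(F)F
Why: Soft enolisation (silyl triflate with a tertiary amine) occurs only at the C11 aldehyde, whose α-CH2 (C9) is accessible, whereas enolising the C6 aldehyde would require removal of H5 between two quaternary carbons and would create a badly strained exocyclic enol ether, so one equivalent should give the mono enol ether with C5 intact.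

Step 9
Reactants: 13 (1R,2S)-2,6,6-trimethyl-2-[(E)-2-(triisopropylsilyloxy)ethenyl]cyclohexane-1-carbaldehyde
Product: 15 (1R)-1-[(1R,2S)-2,6,6-trimethyl-2-{(E)-2-(triisopropylsilyloxy)ethenyl}cyclohexyl]but-3-yn-1-ol, via diisopinocampheylborinate ester 14 (not isolated)
Conditions: B-allenyl-bis(isopinocampheyl)borane [from (−)-α-pinene], Et2O, −78 °C; then NaOH, H2O2, 0 °C
Reagents that add atoms: B-allenyl-bis(isopinocampheyl)borane from (−)-α-pinene, C=C=CB([C@H]1C[C@H]2C[C@@H]([C@@H]1C)C2(C)C)[C@H]1C[C@H]2C[C@@H]([C@@H]1C)C2(C)C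
Why: In this asymmetric propargylboration the allenylborane reacts through a closed six-membered SE2′ transition state to give the homopropargylic alcohol, and the isopinocampheyl groups from (−)-α-pinene direct attack to the Re face of the C6 aldehyde (the sense established for the corresponding allylborane), which sets C6 as R under reagent control and turns any minor enantiomer carried from step 2 into a separable diastereomer.

Step 10
Reactants: 15 (1R)-1-[(1R,2S)-2,6,6-trimethyl-2-{(E)-2-(triisopropylsilyloxy)ethenyl}cyclohexyl]but-3-yn-1-ol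
Product: 16 tert-butyldimethylsilyl ether of 15 (ring A silyl enol ether–alkyne, 6-O-TBS)
Conditions: TBSOTf, 2,6-lutidine, CH2Cl2, −78 → 0 °C
Reagents that add atoms: tert-butyldimethylsilyl trifluoromethanesulfonate, CC(C)(C)[Si](C)(C)OS(=O)(=O)C(F)(F)F
Why: Silyl ether formation with a silyl triflate protects the hindered secondary alcohol, and 2,6-lutidine keeps the medium non-acidic so that the enol ether and the terminal alkyne survive.

Step 11
Reactants: 16 tert-butyldimethylsilyl ether of 15 (ring A silyl enol ether–alkyne, 6-O-TBS)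
Product: 17 (1R,4R,4aR,8aR)-4-(tert-butyldimethylsilyloxy)-5,5,8a-trimethyl-2-methylidenedecahydronaphthalene-1-carbaldehyde
Conditions: Ph3PAuCl (10 mol %), AgBF4 (10 mol %), CH2Cl2/MeOH 10:1, 25 → 40 °C
Reagents that add atoms: none
Why: Cationic monovalent gold (Ph3PAu+ after chloride abstraction by AgBF4) coordinates the terminal alkyne, carbon C9 of the silyl enol ether attacks the internal carbon C8 anti to gold, and methanol then takes the silyl group from the oxocarbenium ion and protonates the vinyl–gold bond, releasing the C11 aldehyde, the 8(17)-methylene and the catalyst. The closest known reaction is the gold-catalysed carbocyclisation of silyl enol ethers onto alkynes (Conia-ene type). Ring B closes in the 6-exo-dig mode, attack at the internal carbon C8 of the terminal alkyne being preferred over 7-endo attack at C17. The new stereocentre C9 is controlled by the chair-like transition state of the forming trans-fused ring, in which the axial methyl C20 eclipses the enol double bond to minimise allylic strain and C11 therefore becomes equatorial, which is also the arrangement expected on equilibration of this epimerisable α-carbon. The step needs exo regioselectivity and C–C bond formation faster than solvolysis of the alkyne or hydrolysis of the enol ether, and the substrate secures this by holding C6 and C9 trans-diequatorial on ring A (C5, C6 and C10 are already fixed), so that C9 lies within bonding distance of C8.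

Step 12
Reactants: 17 (1R,4R,4aR,8aR)-4-(tert-butyldimethylsilyloxy)-5,5,8a-trimethyl-2-methylidenedecahydronaphthalene-1-carbaldehyde
Product: 18 tert-butyl{[(1R,4R,4aS,8aR)-4-ethenyl-4a,8,8-trimethyl-3-methylidenedecahydronaphthalen-1-yl]oxy}dimethylsilane
Conditions: Ph3PCH3Br, KN(SiMe3)2, THF, −78 → 0 °C
Reagents that add atoms: methyltriphenylphosphonium bromide, C[P+](c1ccccc1)(c1ccccc1)c1ccccc1.[Br-]
Why: Wittig methylenation with the non-stabilised ylide at low temperature, where carbonyl addition should outrun deprotonation at C9 so that neither epimerisation nor migration of the 8(17)-alkene into conjugation is expected, adds C12 and leaves C9 no longer epimerisable.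

Step 13
Reactants: 18 tert-butyl{[(1R,4R,4aS,8aR)-4-ethenyl-4a,8,8-trimethyl-3-methylidenedecahydronaphthalen-1-yl]oxy}dimethylsilane
Product: 19 8,17-epoxide of 18 (spiro-oxirane at C8 with oxygen on the face opposite C20)
Conditions: mCPBA (1.1 equiv), NaHCO3, CH2Cl2, 0 °C
Reagents that add atoms: 3-chloroperoxybenzoic acid, OOC(=O)c1cccc(Cl)c1
Why: In this Prilezhaev epoxidation the 1,1-disubstituted exocyclic alkene is far more nucleophilic than the monosubstituted vinyl group, and the peracid approaches C8 equatorially from the face opposite the axial methyl C20 (the course known for 8(17)-labdenes), which sets the C8–O bond anti to C20.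

Step 14
Reactants: 19 8,17-epoxide of 18 (spiro-oxirane at C8 with oxygen on the face opposite C20)
Product: 20 (1S,2S,4R,4aR,8aR)-4-(tert-butyldimethylsilyloxy)-1-ethenyl-2,5,5,8a-tetramethyldecahydronaphthalen-2-ol
Conditions: LiAlH4, THF, 0 → 66 °C
Reagents that add atoms: none
Why: Hydride reduction of the epoxide by SN2 attack at the unsubstituted carbon C17 keeps the C8–O bond and its configuration and turns C17 into the axial methyl, while the silyl ether and the vinyl group are inert.

Step 15
Reactants: 21 methyl acetoacetate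
Product: 22 methyl (2E)-3-(trifluoromethanesulfonyloxy)but-2-enoate
Conditions: Tf2O, aq. Me4NOH, toluene, 5 °C
Reagents that add atoms: trifluoromethanesulfonic anhydride, FC(F)(F)S(=O)(=O)OS(=O)(=O)C(F)(F)F
Why: Enol triflate formation by O-sulfonylation of the β-keto ester enolate, which with the non-chelating tetramethylammonium counter-ion reacts in its extended form and gives the E isomer (triflate trans to the ester), whereas a chelated lithium enolate would give Z.

Step 16
Reactants: 20 (1S,2S,4R,4aR,8aR)-4-(tert-butyldimethylsilyloxy)-1-ethenyl-2,5,5,8a-tetramethyldecahydronaphthalen-2-ol; 22 methyl (2E)-3-(trifluoromethanesulfonyloxy)but-2-enoate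
Product: 24 methyl (2E)-5-[(1S,2S,4R,4aR,8aR)-4-(tert-butyldimethylsilyloxy)-2-hydroxy-2,5,5,8a-tetramethyldecahydronaphthalen-1-yl]-3-methylpent-2-enoate, via B-alkyl-9-borabicyclo[3.3.1]nonane 23 (not isolated)
Conditions: 9-BBN-H (3 equiv), THF, 0 → 50 °C; then 22, Pd(dppf)Cl2 (5 mol %), AsPh3, aq. K3PO4, DMF, 25 °C
Reagents that add atoms: none
Why: Anti-Markovnikov hydroboration of the terminal vinyl group places boron on C12, and the B-alkyl Suzuki–Miyaura coupling with the enol triflate proceeds with retention of alkene geometry, which joins C12 to C13 and gives the 13E-enoate.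

Step 17
Reactants: 24 methyl (2E)-5-[(1S,2S,4R,4aR,8aR)-4-(tert-butyldimethylsilyloxy)-2-hydroxy-2,5,5,8a-tetramethyldecahydronaphthalen-1-yl]-3-methylpent-2-enoate
Product: 25 methyl (2E)-5-[(1S,2S,4R,4aR,8aR)-2,4-dihydroxy-2,5,5,8a-tetramethyldecahydronaphthalen-1-yl]-3-methylpent-2-enoate
Conditions: HF·pyridine, pyridine, THF, 0 → 25 °C
Reagents that add atoms: none
Why: Fluoride-driven desilylation (formation of the strong Si–F bond) removes the hindered secondary silyl ether without affecting the tertiary alcohol, the ester or the E-alkene.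

**Compound list**

1 | 2,2,6-trimethylcyclohexan-1-one | CC1CCCC(C)(C)C1=O | starting material
2 | allyl chloroformate | C=CCOC(=O)Cl | starting material
3 | allyl 2,6,6-trimethylcyclohex-1-en-1-yl carbonate | C=CCOC(=O)OC1=C(C)CCCC1(C)C | intermediate
4 | (S)-2-allyl-2,6,6-trimethylcyclohexan-1-one | C=CC[C@]1(C)CCCC(C)(C)C1=O | intermediate
5 | (S)-2,6,6-trimethyl-2-[(E)-prop-1-en-1-yl]cyclohexan-1-one | C/C=C/[C@]1(C)CCCC(C)(C)C1=O | intermediate
6 | secondary ozonide of 5, 3-methyl-5-[(1S)-1,3,3-trimethyl-2-oxocyclohexyl]-1,2,4-trioxolane (trioxolane carbons as a mixture) | CC1OOC(O1)[C@]1(C)CCCC(C)(C)C1=O | intermediate (not isolated)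
7 | (S)-1,3,3-trimethyl-2-oxocyclohexane-1-carbaldehyde | O=C[C@]1(C)CCCC(C)(C)C1=O | intermediate
8 | (S)-2-ethenyl-2,6,6-trimethylcyclohexan-1-one | C=C[C@]1(C)CCCC(C)(C)C1=O | intermediate (not isolated)
9 | (S)-1-ethenyl-1,3,3-trimethyl-2-methylidenecyclohexane | C=C[C@]1(C)CCCC(C)(C)C1=C | intermediate
10 | trans-fused B-thexylborinane, 2-(2,3-dimethylbutan-2-yl)-4a,8,8-trimethyldecahydro-2-benzoborinine (boron between C6 and C11, H5 anti to C20) | CC(C)C(C)(C)B1CC[C@]2(C)CCCC(C)(C)[C@H]2C1 | intermediate (not isolated)
11 | 2-[(1S,2R)-2-(hydroxymethyl)-1,3,3-trimethylcyclohexyl]ethan-1-ol | OCC[C@]1(C)CCCC(C)(C)[C@H]1CO | intermediate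
12 | (1R,2S)-2,6,6-trimethyl-2-(2-oxoethyl)cyclohexane-1-carbaldehyde | O=CC[C@]1(C)CCCC(C)(C)[C@H]1C=O | intermediate
13 | (1R,2S)-2,6,6-trimethyl-2-[(E)-2-(triisopropylsilyloxy)ethenyl]cyclohexane-1-carbaldehyde | CC(C)[Si](C(C)C)(C(C)C)O/C=C/[C@]1(C)CCCC(C)(C)[C@H]1C=O | intermediate
14 | diisopinocampheylborinate ester of 15 (isopinocampheyl groups from (−)-α-pinene) | CC(C)[Si](C(C)C)(C(C)C)O/C=C/[C@]1(C)CCCC(C)(C)[C@H]1[C@H](OB([C@H]2C[C@H]3C[C@@H]([C@@H]2C)C3(C)C)[C@H]2C[C@H]3C[C@@H]([C@@H]2C)C3(C)C)CC#C | intermediate (not isolated)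
15 | (1R)-1-[(1R,2S)-2,6,6-trimethyl-2-{(E)-2-(triisopropylsilyloxy)ethenyl}cyclohexyl]but-3-yn-1-ol | CC(C)[Si](C(C)C)(C(C)C)O/C=C/[C@]1(C)CCCC(C)(C)[C@H]1[C@H](O)CC#C | intermediate
16 | tert-butyl{[(1R)-1-{(1R,2S)-2,6,6-trimethyl-2-[(E)-2-(triisopropylsilyloxy)ethenyl]cyclohexyl}but-3-yn-1-yl]oxy}dimethylsilane (key-step precursor) | CC(C)[Si](C(C)C)(C(C)C)O/C=C/[C@]1(C)CCCC(C)(C)[C@H]1[C@H](O[Si](C)(C)C(C)(C)C)CC#C | intermediate
17 | (1R,4R,4aR,8aR)-4-(tert-butyldimethylsilyloxy)-5,5,8a-trimethyl-2-methylidenedecahydronaphthalene-1-carbaldehyde (key-step product) | O=C[C@H]1[C@]2(C)CCCC(C)(C)[C@H]2[C@H](O[Si](C)(C)C(C)(C)C)CC1=C | intermediate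
18 | tert-butyl{[(1R,4R,4aS,8aR)-4-ethenyl-4a,8,8-trimethyl-3-methylidenedecahydronaphthalen-1-yl]oxy}dimethylsilane | C=C[C@H]1[C@]2(C)CCCC(C)(C)[C@H]2[C@H](O[Si](C)(C)C(C)(C)C)CC1=C | intermediate
19 | 8,17-epoxide of 18 (spiro-oxirane at C8, oxygen anti to C20; C8 S, C9 S) | C=C[C@H]1[C@]2(C)CCCC(C)(C)[C@H]2[C@H](O[Si](C)(C)C(C)(C)C)C[C@@]13CO3 | intermediate
20 | (1S,2S,4R,4aR,8aR)-4-(tert-butyldimethylsilyloxy)-1-ethenyl-2,5,5,8a-tetramethyldecahydronaphthalen-2-ol | C=C[C@H]1[C@]2(C)CCCC(C)(C)[C@H]2[C@H](O[Si](C)(C)C(C)(C)C)C[C@]1(C)O | intermediate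
21 | methyl acetoacetate | CC(=O)CC(=O)OC | starting material
22 | methyl (2E)-3-(trifluoromethanesulfonyloxy)but-2-enoate | COC(=O)/C=C(\C)OS(=O)(=O)C(F)(F)F | intermediate
23 | 9-{2-[(1S,2S,4R,4aR,8aR)-4-(tert-butyldimethylsilyloxy)-2-hydroxy-2,5,5,8a-tetramethyldecahydronaphthalen-1-yl]ethyl}-9-borabicyclo[3.3.1]nonane | C1CCC2CCCC1B2CC[C@H]1[C@]3(C)CCCC(C)(C)[C@H]3[C@H](O[Si](C)(C)C(C)(C)C)C[C@]1(C)O | intermediate (not isolated)
24 | methyl (2E)-5-[(1S,2S,4R,4aR,8aR)-4-(tert-butyldimethylsilyloxy)-2-hydroxy-2,5,5,8a-tetramethyldecahydronaphthalen-1-yl]-3-methylpent-2-enoate | COC(=O)/C=C(\C)CC[C@H]1[C@]2(C)CCCC(C)(C)[C@H]2[C@H](O[Si](C)(C)C(C)(C)C)C[C@]1(C)O | intermediate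
25 | methyl (2E)-5-[(1S,2S,4R,4aR,8aR)-2,4-dihydroxy-2,5,5,8a-tetramethyldecahydronaphthalen-1-yl]-3-methylpent-2-enoate (CNP0289884.1) | COC(=O)/C=C(\C)CC[C@H]1[C@]2(C)CCCC(C)(C)[C@H]2[C@H](O)C[C@]1(C)O | target

**Step count and risks**

Total step count: 17. Longest linear sequence: 16 steps (steps 1–14, 16 and 17); step 15 prepares the coupling partner.

The three steps most likely to fail:

1. Step 11 (key step). The 6-exo-dig closure at the neopentyl carbon C9 may be slower than solvolysis of the gold-activated alkyne by methanol or protodesilylation of the enol ether, so that open-chain carbonyl compounds form instead of ring B. The fallback sets out from 13 and comes back at 17, and makes the same C8–C9 bond by palladium-catalysed enolate alkenylation instead of π-acid activation. Aldehyde 13 would be 2-bromoallylated under reagent control, using 2-bromoallyl(tributyl)stannane and the appropriate enantiomer of a 1,2-diphenylethylenediamine-derived bis(sulfonamido)bromoborane, to give (1R)-3-bromo-1-[(1R,2S)-2,6,6-trimethyl-2-{(E)-2-(triisopropylsilyloxy)ethenyl}cyclohexyl]but-3-en-1-ol F1. Silylation (TBSOTf, 2,6-lutidine) would give its tert-butyldimethylsilyl ether F2. Pd2(dba)3, t-Bu3P and CsF in toluene at 80 °C would then join the alkenyl bromide carbon C8 to the fluoride-activated enol ether carbon C9 (intramolecular α-alkenylation of an aldehyde enolate equivalent) and give aldehyde 17 directly.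

2. Step 5. Olefination of the ketone flanked by two quaternary carbons may stall, or tert-butoxide may attack the formyl group of 7 and cleave it off (retro-Claisen fragmentation) before the ylide reacts. The fallback sets out from 7 and comes back at 9, and introduces C6 by addition and elimination instead of olefination. Aldehyde 7 would be methylenated alone with salt-free Ph3P=CH2 in THF at −78 °C and vinyl ketone 8 isolated. MeLi with CeCl3 at −78 °C would add to the non-enolisable ketone and give (2S)-2-ethenyl-1,2,6,6-tetramethylcyclohexan-1-ol F3, either carbinol epimer being usable. Syn-elimination with the Burgess reagent in warm toluene, which can only proceed toward the new methyl group because both ring neighbours are quaternary, would give diene 9.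

3. Step 9. Reagent and substrate facial preferences at the C6 aldehyde may oppose each other (mismatched double diastereoselection), or addition to the hindered aldehyde may be too slow at low temperature, so that facial control at C6 is lost. The fallback sets out from 13 and comes back at 15, and sets C6 by ketone reduction instead of C–C bond formation. Zinc-mediated Barbier addition of 3-bromoprop-1-yne to 13 in THF would give the C6-epimeric homopropargylic alcohols F4. Buffered Dess–Martin oxidation would give the β,γ-alkynyl ketone F5. Corey–Bakshi–Shibata reduction with the (S)-methyl oxazaborolidine and BH3·SMe2, which distinguishes the bulky ring substituent from the propargyl methylene, would return the (R)-alcohol 15.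

**Further compounds**

F1 | step 11 | (1R)-3-bromo-1-[(1R,2S)-2,6,6-trimethyl-2-{(E)-2-(triisopropylsilyloxy)ethenyl}cyclohexyl]but-3-en-1-ol | CC(C)[Si](C(C)C)(C(C)C)O/C=C/[C@]1(C)CCCC(C)(C)[C@H]1[C@H](O)CC(Br)=C
F2 | step 11 | tert-butyldimethylsilyl ether of F1 | CC(C)[Si](C(C)C)(C(C)C)O/C=C/[C@]1(C)CCCC(C)(C)[C@H]1[C@H](O[Si](C)(C)C(C)(C)C)CC(Br)=C
F3 | step 5 | (2S)-2-ethenyl-1,2,6,6-tetramethylcyclohexan-1-ol (both C1 epimers) | C=C[C@]1(C)CCCC(C)(C)C1(C)O
F4 | step 9 | 1-[(1R,2S)-2,6,6-trimethyl-2-{(E)-2-(triisopropylsilyloxy)ethenyl}cyclohexyl]but-3-yn-1-ol (mixture of carbinol epimers) | CC(C)[Si](C(C)C)(C(C)C)O/C=C/[C@]1(C)CCCC(C)(C)[C@H]1C(O)CC#C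
F5 | step 9 | 1-[(1R,2S)-2,6,6-trimethyl-2-{(E)-2-(triisopropylsilyloxy)ethenyl}cyclohexyl]but-3-yn-1-one | CC(C)[Si](C(C)C)(C(C)C)O/C=C/[C@]1(C)CCCC(C)(C)[C@H]1C(=O)CC#C
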